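**Assumption:** the target has no stereocentre and the diaryl ether axis rotates freely, so it is achiral and is made as the single constitution drawn.

## Retrosynthetic overview

1. Target 10 ⇐ bis(methyl ether) 9 by global O-demethylation.
2. 9 ⇐ the diaryl C–O bond. Both termini (the phenol oxygen of ring B and the guaiacol-type ring carbon of ring A) are innately nucleophilic, so ring A is used with reversed polarity as an aryl-cation equivalent: the aryl(TMP)-λ3-iodane 8, made in the flask from iodide 6.
3. 6 ⇐ aniline 4 (Sandmeyer) ⇐ o-anisidine 3 (NH2-directed dibromination). Ring B phenol 2 ⇐ guaiacol 1 (tribromination).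
4. No ring is formed. Both benzene rings are bought; all five bromines are in place before the rings are joined.

## Route

Step 1
Reactants: 1 guaiacol (2-methoxyphenol)
Product: 2 2,3,4-tribromo-6-methoxyphenol (4,5,6-tribromoguaiacol)
Conditions: Br2 (3.2 equiv), AcOH, 20 → 60 °C; aq. NaHSO3; recrystallise
Reagents that add atoms: bromine, BrBr
Why: Electrophilic aromatic bromination in which the free OH directs the first two bromines to its para and ortho positions and the OMe group directs the third to its own para position, the pattern of the classical tribromoguaiacol.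

Step 2
Reactants: 3 o-anisidine (2-methoxyaniline)
Product: 4 2,4-dibromo-6-methoxyaniline
Conditions: NBS (2.05 equiv), MeCN, 0 °C → rt
Reagents that add atoms: N-bromosuccinimide, O=C1CCC(=O)N1Br
Why: Electrophilic aromatic bromination governed by the NH2 group, which directs to its para position and its one free ortho position (the other ortho site carries OMe), and stops at the dibromide with two equivalents of NBS.

Step 3
Reactants: 4 2,4-dibromo-6-methoxyaniline
Product: 6 1,5-dibromo-2-iodo-3-methoxybenzene, via diazonium hydrogen sulfate 5 (not isolated)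
Conditions: NaNO2, H2SO4/AcOH/H2O, 0–5 °C; then KI, H2O, 0 → 50 °C
Reagents that add atoms: potassium iodide, [K+].[I-]
Why: Sandmeyer-type iododediazoniation in which diazotisation in sulfuric acid (no chloride, so the C–Br bonds activated by N2+ cannot exchange) is followed by copper-free replacement of N2 by iodide at the same carbon.

Step 4
Reactants: 6 1,5-dibromo-2-iodo-3-methoxybenzene; 2 2,3,4-tribromo-6-methoxyphenol
Product: 9 1,2,3-tribromo-4-(2,4-dibromo-6-methoxyphenoxy)-5-methoxybenzene, via hydroxy(tosyloxy)iodane 7 (not isolated), via aryl(TMP)iodonium tosylate 8 (not isolated)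
Conditions: one pot: mCPBA (1.05 equiv), TsOH·H2O (1.05 equiv), MeCN, 77 °C, 30 min; then 1,3,5-trimethoxybenzene (1.1 equiv), 77 °C → rt; then 2 (1.2 equiv), K2CO3 (5 equiv), 4 Å MS, 65 °C, 12 h
Reagents that add atoms: none
Why: Koser-type oxidation of the aryl iodide and SEAr on 1,3,5-trimethoxybenzene (complete before phenol 2 is added) give an aryl(TMP)iodonium salt, and metal-free O-arylation by ligand exchange and ligand coupling at iodine(III) then transfers the electron-poor 2,6-disubstituted aryl group (not the electron-rich TMP dummy, and with no ortho hydrogen for an aryne pathway) to the phenoxide of 2, a reaction type known to tolerate tetra-ortho-substituted diaryl ethers.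

Step 5
Reactants: 9 1,2,3-tribromo-4-(2,4-dibromo-6-methoxyphenoxy)-5-methoxybenzene
Product: 10 3,4,5-tribromo-2-(2,4-dibromo-6-hydroxyphenoxy)phenol
Conditions: BBr3 (5 equiv), CH2Cl2, −78 °C → rt, 16 h; then MeOH/H2O, 0 °C
Reagents that add atoms: none
Why: BBr3-mediated cleavage of both aryl methyl ethers (Lewis-acid activation, then bromide SN2 at methyl) leaves the diaryl ether and the five C–Br bonds untouched and gives the achiral target.

## Compound list

1 | guaiacol (2-methoxyphenol) | COc1ccccc1O | starting material
2 | 2,3,4-tribromo-6-methoxyphenol | COc1cc(Br)c(Br)c(Br)c1O | intermediate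
3 | o-anisidine (2-methoxyaniline) | COc1ccccc1N | starting material
4 | 2,4-dibromo-6-methoxyaniline | COc1cc(Br)cc(Br)c1N | intermediate
5 | 2,4-dibromo-6-methoxybenzenediazonium hydrogen sulfate | COc1cc(Br)cc(Br)c1[N+]#N.OS(=O)(=O)[O-] | intermediate
6 | 1,5-dibromo-2-iodo-3-methoxybenzene | COc1cc(Br)cc(Br)c1I | intermediate
7 | 1,5-dibromo-2-[hydroxy(tosyloxy)-λ3-iodanyl]-3-methoxybenzene | COc1cc(Br)cc(Br)c1I(O)OS(=O)(=O)c1ccc(C)cc1 | intermediate
8 | (2,4-dibromo-6-methoxyphenyl)(2,4,6-trimethoxyphenyl)iodonium tosylate | COc1cc(OC)c([I+]c2c(OC)cc(Br)cc2Br)c(OC)c1.Cc1ccc(cc1)S(=O)(=O)[O-] | intermediate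
9 | 1,2,3-tribromo-4-(2,4-dibromo-6-methoxyphenoxy)-5-methoxybenzene | COc1cc(Br)cc(Br)c1Oc1c(OC)cc(Br)c(Br)c1Br | intermediate
10 | 3,4,5-tribromo-2-(2,4-dibromo-6-hydroxyphenoxy)phenol | Oc1cc(Br)cc(Br)c1Oc1c(O)cc(Br)c(Br)c1Br | target

## Step count and risks

Total step count: 5. Longest linear sequence: 4 steps (3 → 4 → 6 → 9 → 10); the branch 1 → 2 is one step.

**Most likely to fail, first: step 4.** The telescoped iodane formation and ligand coupling must form a tetra-ortho-substituted ether from a weakly nucleophilic phenoxide. The fallback sets out from 2 and comes back to the route at 10, using normal polarity. Phenoxide 2 displaces fluoride from purchased 3,5-dibromo-2-fluorobenzaldehyde (O=Cc1cc(Br)cc(Br)c1F) with K2CO3 in DMAc at 100 °C. This SNAr, activated by the ortho formyl group, gives 3,5-dibromo-2-(2,3,4-tribromo-6-methoxyphenoxy)benzaldehyde F5. Baeyer–Villiger oxidation with mCPBA in CH2Cl2 turns the formyl group into the formate ester, 3,5-dibromo-2-(2,3,4-tribromo-6-methoxyphenoxy)phenyl formate F6. BBr3 followed by a methanol/water quench removes both the methyl ether and the formate and gives 10.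

**Second: step 1.** The third bromine may enter ortho instead of para to OMe, or a fourth may add. The fallback sets out from 1 and comes back at 2, installing the bromine para to OMe first. Acetylation (Ac2O, pyridine) gives 2-methoxyphenyl acetate F1. Because OAc is a weaker donor than OMe, NBS in MeCN brominates para to OMe and gives 5-bromo-2-methoxyphenyl acetate F2. Hydrolysis (NaOH, MeOH/H2O, then acid) gives 5-bromo-2-methoxyphenol F3. Br2 (2.1 equiv) in AcOH then brominates only the positions ortho and para to the free OH, which gives 2 without regiochemical ambiguity.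

**Third: step 3.** The hindered, weakly basic aniline may give phenol or reduction by-products in the aqueous iodide step. The fallback sets out from 4 and comes back at 6, separating diazotisation from iodide delivery. The diazonium salt 5 is quenched into pyrrolidine/K2CO3 at 0 °C and isolated as the stable triazene, 1-[(2,4-dibromo-6-methoxyphenyl)diazenyl]pyrrolidine F4. Anhydrous iodo-de-triazenation with NaI/TMSCl in MeCN at 60 °C then gives 6.

## Further compounds

F1 | step 1 | 2-methoxyphenyl acetate | COc1ccccc1OC(C)=O
F2 | step 1 | 5-bromo-2-methoxyphenyl acetate | COc1ccc(Br)cc1OC(C)=O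
F3 | step 1 | 5-bromo-2-methoxyphenol | COc1ccc(Br)cc1O
F4 | step 3 | 1-[(2,4-dibromo-6-methoxyphenyl)diazenyl]pyrrolidine | COc1cc(Br)cc(Br)c1N=NN1CCCC1
F5 | step 4 | 3,5-dibromo-2-(2,3,4-tribromo-6-methoxyphenoxy)benzaldehyde | O=Cc1cc(Br)cc(Br)c1Oc1c(OC)cc(Br)c(Br)c1Br
F6 | step 4 | 3,5-dibromo-2-(2,3,4-tribromo-6-methoxyphenoxy)phenyl formate | O=COc1cc(Br)cc(Br)c1Oc1c(OC)cc(Br)c(Br)c1Br
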